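**Retrosynthetic overview**

Numbering: ring A = C14–C18 (C17=O, C18 isopropyl), ring B = C1, C2, C12–C15 (C15 methyl, C12 OH), ring C = C2–C6, C10–C12 (C3 and C11 methyls), ring D = C6–C10 (C7 methyl); β is the face of the C15 methyl.
Feature: the C10–C11 epoxide of ring C is the oxide of a tetrasubstituted alkene that lies in a cyclooct-4-ene relation to C4; with a carbonyl at C4 this is what a [3,3] shift of the enol ether C5=C4–O–C11 onto the ring D alkene C10=C6 leaves behind.
Disconnections: epoxide ⇒ C12-OH-directed epoxidation of C10=C11; C4 methylene ⇒ C4 ketone; ring C ⇒ Claisen ring expansion of a 2-methylenepyran (C2, C3, C4, O, C11, C12) ⇒ δ-lactone; C11 ⇒ methyl addition to a C11 dienone made from a C12 aldehyde and the ring D alkenyllithium; C2–C3 ⇒ enolate alkylation with lactate triflate.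
Hydrindanone (rings A and B) ⇒ (S)-carvone: reductive propargylation (C15), alkyne hydration and aldol (ring A), Criegee cleavage (C12–O), hydroxyl-directed hydrogenation (C14, C18).
Order of rings: B (from carvone) → A → D attached at C11 on a temporary pyran → C by ring expansion (key step) → epoxide last.

Key step: step 21

Remark: the C11 substituents are introduced cyclopentenyl first and methyl last, because under Felkin–Anh control the reverse order (cyclopentenyl metal to a C12-silyloxy methyl ketone) would be expected to give the C11 epimer that rearranges to the C6 epimer.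

**Route**

Step 1
Reactants: 1 3-methylbut-1-yne
Product: 3 4-methylpent-2-yn-1-ol, via lithium acetylide 2 (not isolated)
Conditions: n-BuLi, THF, −78 °C; then (CH2O)n, −78 °C → rt
Reagents that add atoms: formaldehyde (as paraformaldehyde), C=O
Why: Deprotonation of the terminal alkyne and hydroxymethylation of the acetylide is a standard acetylide addition to a carbonyl group.

Step 2
Reactants: 3 4-methylpent-2-yn-1-ol
Product: 4 1-bromo-4-methylpent-2-yne
Conditions: CBr4, PPh3, CH2Cl2, 0 °C
Reagents that add atoms: tetrabromomethane, BrC(Br)(Br)Br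
Why: The Appel reaction should convert the primary propargylic alcohol into the bromide under neutral conditions without allene formation.

Step 3
Reactants: 5 (S)-carvone; 4 1-bromo-4-methylpent-2-yne
Product: 7 (2S,5S)-2-methyl-2-(4-methylpent-2-yn-1-yl)-5-(prop-1-en-2-yl)cyclohexan-1-one, via lithium enolate 6 (not isolated)
Conditions: Li, NH3(l), THF, t-BuOH (1 equiv), −78 °C; isoprene; then 4, −78 → −33 °C
Reagents that add atoms: none
Why: In this Birch-type reductive alkylation lithium in ammonia gives the C14–C15 enolate regiospecifically, and the bromide should attack C15 axially on the half-chair with the isopropenyl group equatorial, so that the new chain comes out cis to the isopropenyl group (the minor C15 epimer is removed by chromatography).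

Step 4
Reactants: 7 alkynyl ketone
Product: 8 (2S,5S)-2-methyl-2-(4-methyl-2-oxopentyl)-5-(prop-1-en-2-yl)cyclohexan-1-one
Conditions: Ph3PAuCl (2 mol %), AgOTf (2 mol %), H2O, 1,4-dioxane, 60 °C
Reagents that add atoms: water, O
Why: In this gold-catalysed alkyne hydration the ring carbonyl oxygen attacks the proximal alkyne carbon (5-exo), which places the new carbonyl at C17 and gives the 1,4-diketone.

Step 5
Reactants: 8 1,4-diketone
Product: 9 (5S,7aS)-3-isopropyl-7a-methyl-5-(prop-1-en-2-yl)-1,4,5,6,7,7a-hexahydro-2H-inden-2-one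
Conditions: KOH, EtOH, 80 °C
Reagents that add atoms: none
Why: Intramolecular aldol condensation of the C18 methylene onto the C14 ketone closes ring A as the tetrasubstituted cyclopentenone, while the alternative bridged aldol is reversible and cannot dehydrate.

Step 6
Reactants: 9 bicyclic enone
Product: 11 (5S,7aS)-3-isopropyl-7a-methyl-2-oxo-2,4,5,6,7,7a-hexahydro-1H-inden-5-yl acetate, via methoxy hydroperoxide 10 (not isolated)
Conditions: O3, CH2Cl2/MeOH, −78 °C; then Ac2O, Et3N, DMAP (cat.), CH2Cl2, 0 → 40 °C
Reagents that add atoms: ozone, O=[O+][O-]; methanol, CO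
Why: Ozone cleaves the electron-rich isopropenyl group in preference to the deactivated enone, and acetylation of the methoxy hydroperoxide triggers a Criegee rearrangement in which the C12 ring carbon migrates to oxygen with retention.

Step 7
Reactants: 11 acetate
Product: 12 (5S,7aS)-5-hydroxy-3-isopropyl-7a-methyl-1,4,5,6,7,7a-hexahydro-2H-inden-2-one
Conditions: p-TsOH (cat.), MeOH, 40 °C
Reagents that add atoms: none
Why: Acid-catalysed transesterification frees the alcohol without the base that could cause vinylogous β-elimination of the δ-acetoxy enone.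

Step 8
Reactants: 12 hydroxy enone
Product: 13 (3R,3aS,5S,7aS)-5-hydroxy-3-isopropyl-7a-methyloctahydro-2H-inden-2-one
Conditions: [Ir(cod)(PCy3)(py)]PF6 (10 mol %), H2 (20 bar), CH2Cl2, rt
Reagents that add atoms: none
Why: In this hydroxyl-directed hydrogenation the axial C12 hydroxyl on the α face binds the cationic iridium catalyst, so both hydrogens should be delivered to the α face of C14=C18, which sets H-14 trans to the C15 methyl (trans-hydrindane) and H-18 α (isopropyl β).

Step 9
Reactants: 13 hydroxy ketone
Product: 14 C17 ethylene ketal of 13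
Conditions: HOCH2CH2OH, HC(OEt)3, p-TsOH (cat.), CH2Cl2, rt
Reagents that add atoms: ethane-1,2-diol, OCCO
Why: Acid-catalysed ketalisation with orthoformate as water scavenger runs at room temperature, so the C18 centre next to the only ketone should not epimerise.

Step 10
Reactants: 14 hydroxy ketal
Product: 15 trans-hydrindanone (C12 ketone, C17 dioxolane, 18β-isopropyl)
Conditions: Dess–Martin periodinane, pyridine, CH2Cl2, 0 °C → rt
Reagents that add atoms: none
Why: Dess–Martin oxidation of the secondary alcohol gives the C12 ketone under buffered conditions that leave the ketal intact.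

Step 11
Reactants: 16 ethyl (S)-lactate
Product: 17 ethyl (S)-2-(trifluoromethylsulfonyloxy)propanoate
Conditions: Tf2O, 2,6-lutidine, CH2Cl2, −78 → 0 °C
Reagents that add atoms: trifluoromethanesulfonic anhydride, O=S(=O)(OS(=O)(=O)C(F)(F)F)C(F)(F)F
Why: O-Sulfonylation of the α-hydroxy ester does not touch the stereocentre.

Step 12
Reactants: 15 trans-hydrindanone; 17 lactate triflate
Product: 19 keto ester (15 with the (2S)-1-ethoxy-1-oxopropan-2-yl group at C2α), via lithium enolate 18 (not isolated)
Conditions: LiN(i-Pr)2, THF, −78 °C; then 17, −78 → −30 °C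
Reagents that add atoms: none
Why: Kinetic deprotonation of the trans-hydrindanone occurs at C2 (away from the ring fusion), and SN2 alkylation of the enolate by the α-triflyloxy ester inverts the lactate centre (C3 is S in 19), while the chain ends equatorial (α) at C2 because the axial β approach is blocked by the C15 methyl and C2 can equilibrate.

Step 13
Reactants: 19 keto ester
Product: 21 C12 vinyl carbinol triethylsilyl ether (12β-vinyl; 12α-OSiEt3), via bromomagnesium alkoxide 20 (not isolated)
Conditions: CH2=CHMgBr (THF solution), toluene, −78 °C; then Et3SiOTf, 2,6-lutidine, −78 → −20 °C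
Reagents that add atoms: vinylmagnesium bromide, C=C[Mg]Br; triethylsilyl trifluoromethanesulfonate, CC[Si](CC)(CC)OS(=O)(=O)C(F)(F)F
Why: Grignard 1,2-addition to the ketone (much faster than to the ester at −78 °C) by equatorial attack trans to the C2 substituent should give the axial C12 alkoxide, which is silylated in the flask before it can lactonise onto C4.

Step 14
Reactants: 21 vinyl silyl ether
Product: 23 C12 aldehyde (C11 formyl; 12α-OSiEt3), via ozonide 22 (not isolated)
Conditions: O3, CH2Cl2, −78 °C; then PPh3, −78 °C → rt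
Reagents that add atoms: ozone, O=[O+][O-]
Why: Ozonolysis of the only alkene with reductive work-up gives the aldehyde, whose quaternary α-carbon cannot epimerise.

Step 15
Reactants: 24 cyclopentane-1,3-dione
Product: 25 3-bromocyclopent-2-en-1-one
Conditions: (COBr)2, DMF (cat.), CH2Cl2, 0 °C → rt
Reagents that add atoms: oxalyl bromide, O=C(Br)C(Br)=O
Why: The enol of the 1,3-dione is converted into the vinylogous acid bromide by Vilsmeier-type activation and addition–elimination.

Step 16
Reactants: 25 3-bromocyclopent-2-en-1-one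
Product: 26 1-bromo-3-methylenecyclopent-1-ene
Conditions: Ph3PCH3Br, KOt-Bu, THF, 0 °C; then 25, 0 °C → rt
Reagents that add atoms: methyltriphenylphosphonium bromide, C[P+](c1ccccc1)(c1ccccc1)c1ccccc1.[Br-]
Why: In this Wittig methylenation the non-stabilised ylide should add 1,2 to the enone carbonyl and give the exocyclic diene.

Step 17
Reactants: 26 1-bromo-3-methylenecyclopent-1-ene; 23 C12 aldehyde
Product: 28 C11 dienyl carbinol (both C11 epimers), via alkenyllithium 27 (not isolated)
Conditions: t-BuLi (2 equiv), Et2O, −78 °C; then 23, THF, −78 °C; AcOH, −78 °C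
Reagents that add atoms: none
Why: Bromine–lithium exchange gives the alkenyllithium, which adds to the aldehyde far faster than to the ester at −78 °C, and the carbinol configuration is irrelevant because it is oxidised next.

Step 18
Reactants: 28 C11 carbinol
Product: 29 C11 dienone
Conditions: Dess–Martin periodinane, pyridine, CH2Cl2, 0 °C
Reagents that add atoms: none
Why: Dess–Martin oxidation of the dienylic alcohol under buffered conditions gives the conjugated ketone without acid-induced ionisation.

Step 19
Reactants: 29 C11 dienone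
Product: 31 δ-lactone (C4–O–C11; 11R; C11 methyl β), via C11 alkoxide 30 (not isolated)
Conditions: MeLi, CeCl3, THF, −78 °C; then −78 → 0 °C; pH 7 buffer
Reagents that add atoms: methyllithium, [Li]C
Why: Organocerium 1,2-addition should follow the Felkin–Anh model (C12–OSiEt3 anti to the incoming methyl, approach past the C13 methylene and not past the substituted C2), which sets C11 with the methyl cis to H-2, and the tertiary alkoxide then closes the δ-lactone by acyl substitution on the ethyl ester.

Step 20
Reactants: 31 δ-lactone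
Product: 32 2-methylenepyran (enol ether C5=C4–O–C11)
Conditions: Cp2TiMe2 (3 equiv), toluene, 70 °C, dark
Reagents that add atoms: dimethyltitanocene, C[Ti+2]C.c1cc[cH-]c1.c1cc[cH-]c1
Why: Petasis methylenation converts the lactone carbonyl into the exocyclic enol ether under non-acidic conditions that spare the ketal, the silyl ether and the diene.

Step 21
Reactants: 32 2-methylenepyran
Product: 33 tetracyclic C4 ketone (cyclooct-4-enone; C10=C11; C7 methylene; 6S)
Conditions: toluene (0.01 M), 2,6-di-tert-butyl-4-methylpyridine (5 mol %), base-washed silylated sealed tube, 170 °C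
Reagents that add atoms: none
Why: Heating brings the enol ether C5=C4–O–C11 and the cyclopentenyl alkene C10=C6 into a six-centre array in which O–C11 breaks while C5–C6 forms, giving the C4 ketone and the tetrasubstituted C10=C11 alkene; the closest known reaction type is the Claisen ring expansion of 2-methylene-6-vinyltetrahydropyrans to cyclooct-4-enones. Ring C is closed by ring enlargement of the pyran: its five carbons (C2, C3, C4, C11, C12) plus C5, C6 and C10 become the eight-membered ring, and the three-carbon bridge C3–C2–C12 forces the new alkene to be cis within the ring (C6 cis to C12). C6 is the only new stereocentre and is fixed by suprafacial transfer from C11: with C12 turned cis to C6 and the C11 methyl towards C9, the oxygen leaves and C5 arrives on the same face of the cyclopentene, which for the 11R configuration of 32 gives 6S whether the array is chair-like or boat-like, since C5 carries no stereochemical information. The step needs the trans-fused pyran to leave its chair, in which the cyclopentenyl group is equatorial; flipping the oxygen end to a twist-boat makes that group pseudo-axial over the C4=C5 π bond, a change that should be eased by the 1,3-diaxial C3-methyl/C12-silyloxy strain of the chair and by the tertiary, dienyl-substituted C11–O bond, which loosens the transition state. The exocyclic diene is locked s-trans, so no [1,5]-hydrogen shift or cycloaddition competes, and the base-washed vessel keeps the exocyclic enol ether from drifting into the ring.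

Step 22
Reactants: 33 C4 ketone
Product: 34 C7-methyl ketone (7S)
Conditions: RhCl(PPh3)3 (10 mol %), H2 (1 bar), benzene, rt
Reagents that add atoms: none
Why: Homogeneous hydrogenation with RhCl(PPh3)3 reduces the 1,1-disubstituted alkene and leaves the tetrasubstituted C10=C11 alkene, and hydrogen should add to the face of ring D that carries H-6 (anti to C5), so that the C7 methyl comes out cis to C5.

Step 23
Reactants: 34 C7-methyl ketone
Product: 35 C4 alcohol (both C4 epimers)
Conditions: NaBH4, MeOH/THF, 0 °C
Reagents that add atoms: none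
Why: Hydride reduction of the ring C ketone gives a carbinol whose configuration is of no consequence.

Step 24
Reactants: 35 C4 alcohol
Product: 38 C4 O-alkyl S-methyl xanthate, via sodium alkoxide 36 (not isolated), via sodium xanthate 37 (not isolated)
Conditions: NaH, THF, 0 °C; CS2; then MeI, 0 °C → rt
Reagents that add atoms: carbon disulfide, S=C=S; iodomethane, CI
Why: Xanthate formation (alkoxide, carbon disulfide, S-methylation) prepares the alcohol for radical deoxygenation.

Step 25
Reactants: 38 xanthate
Product: 39 C4-deoxy silyl ether (C4 methylene; 3R)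
Conditions: Bu3SnH (5 equiv, 0.5 M), AIBN (cat.), toluene, 110 °C
Reagents that add atoms: none
Why: In this Barton–McCombie deoxygenation the C4 radical is reduced by tin hydride, which is kept concentrated so that hydrogen transfer outruns transannular attack on the hindered C10=C11 alkene.

Step 26
Reactants: 39 C4-deoxy silyl ether
Product: 40 C17 ketone silyl ether
Conditions: pyridinium p-toluenesulfonate, acetone/H2O, 50 °C
Reagents that add atoms: water, O
Why: Mild acid-catalysed ketal hydrolysis frees the C17 ketone while the tertiary allylic oxygen is still silylated and cannot ionise.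

Step 27
Reactants: 40 C17 ketone silyl ether
Product: 41 tertiary allylic alcohol (C12–OH; C10=C11)
Conditions: HF·pyridine, pyridine, THF, 0 °C → rt
Reagents that add atoms: none
Why: Fluoride cleaves the Si–O bond under buffered, non-basic conditions, so the C18 centre next to the ketone is not exposed to base.

Step 28
Reactants: 41 tertiary allylic alcohol
Product: 42 target (10S,11R epoxide)
Conditions: VO(acac)2 (10 mol %), t-BuOOH (1.5 equiv), CH2Cl2, 0 °C → rt
Reagents that add atoms: tert-butyl hydroperoxide, CC(C)(C)OO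
Why: In this hydroxyl-directed epoxidation the vanadate ester of the axial C12 hydroxyl should deliver the peroxide oxygen to the face of C10=C11 on which that hydroxyl lies (O–C12–C11=C10 dihedral near 40–50° in the trans-fused ring system), which gives the epoxide syn to the hydroxyl, and the ketone is inert.

**Compound list**

1 | 3-methylbut-1-yne | CC(C)C#C | starting material
2 | lithium 3-methylbut-1-ynide | CC(C)C#C[Li] | intermediate
3 | 4-methylpent-2-yn-1-ol | CC(C)C#CCO | intermediate
4 | 1-bromo-4-methylpent-2-yne | CC(C)C#CCBr | intermediate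
5 | (S)-(+)-carvone | CC1=CC[C@H](C(C)=C)CC1=O | starting material
6 | lithium enolate of (5S)-dihydrocarvone (O–C14=C15) | CC1=C([O-])C[C@@H](C(C)=C)CC1.[Li+] | intermediate
7 | (2S,5S)-2-methyl-2-(4-methylpent-2-yn-1-yl)-5-(prop-1-en-2-yl)cyclohexan-1-one | C[C@@]1(CC#CC(C)C)CC[C@H](C(C)=C)CC1=O | intermediate
8 | (2S,5S)-2-methyl-2-(4-methyl-2-oxopentyl)-5-(prop-1-en-2-yl)cyclohexan-1-one | C[C@@]1(CC(=O)CC(C)C)CC[C@H](C(C)=C)CC1=O | intermediate
9 | (5S,7aS)-3-isopropyl-7a-methyl-5-(prop-1-en-2-yl)-1,4,5,6,7,7a-hexahydro-2H-inden-2-one | CC(C)C1=C2C[C@@H](C(C)=C)CC[C@@]2(C)CC1=O | intermediate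
10 | methoxy hydroperoxide of 9 (isopropenyl turned into C(CH3)(OCH3)OOH) | CC(C)C1=C2C[C@@H](C(C)(OC)OO)CC[C@@]2(C)CC1=O | intermediate
11 | (5S,7aS)-3-isopropyl-7a-methyl-2-oxo-2,4,5,6,7,7a-hexahydro-1H-inden-5-yl acetate | CC(C)C1=C2C[C@@H](OC(C)=O)CC[C@@]2(C)CC1=O | intermediate
12 | (5S,7aS)-5-hydroxy-3-isopropyl-7a-methyl-1,4,5,6,7,7a-hexahydro-2H-inden-2-one | CC(C)C1=C2C[C@@H](O)CC[C@@]2(C)CC1=O | intermediate
13 | (3R,3aS,5S,7aS)-5-hydroxy-3-isopropyl-7a-methyloctahydro-2H-inden-2-one (trans-fused; 12α-OH) | CC(C)[C@H]1C(=O)C[C@]2(C)CC[C@H](O)C[C@@H]12 | intermediate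
14 | C17 ethylene ketal of 13 | CC(C)[C@H]1C2(OCCO2)C[C@]3(C)CC[C@H](O)C[C@@H]13 | intermediate
15 | (3R,3aS,7aS)-3-isopropyl-7a-methylhexahydro-1H-indene-2,5-dione 2-ethylene ketal (C12 ketone, C17 dioxolane) | CC(C)[C@H]1C2(OCCO2)C[C@]3(C)CCC(=O)C[C@@H]13 | intermediate
16 | ethyl (S)-lactate | CCOC(=O)[C@H](C)O | starting material
17 | ethyl (S)-2-(trifluoromethylsulfonyloxy)propanoate | CCOC(=O)[C@H](C)OS(=O)(=O)C(F)(F)F | intermediate
18 | lithium C2=C12 enolate of 15 | CC(C)[C@H]1C2(OCCO2)C[C@]3(C)CC=C([O-])C[C@@H]13.[Li+] | intermediate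
19 | keto ester: 15 with the (2S)-1-ethoxy-1-oxopropan-2-yl group at C2 (α, equatorial; H-2 β) | CC(C)[C@H]1C2(OCCO2)C[C@]3(C)C[C@H]([C@H](C)C(=O)OCC)C(=O)C[C@@H]13 | intermediate
20 | bromomagnesium C12 alkoxide (12β-vinyl, 12α-O) | CC(C)[C@H]1C2(OCCO2)C[C@]3(C)C[C@H]([C@H](C)C(=O)OCC)[C@](C=C)(O[Mg]Br)C[C@@H]13 | intermediate
21 | C12 vinyl carbinol triethylsilyl ether (12β-vinyl, 12α-OSiEt3) | CC(C)[C@H]1C2(OCCO2)C[C@]3(C)C[C@H]([C@H](C)C(=O)OCC)[C@](C=C)(O[Si](CC)(CC)CC)C[C@@H]13 | intermediate
22 | ozonide (1,2,4-trioxolane) of 21 | CC(C)[C@H]1C2(OCCO2)C[C@]3(C)C[C@H]([C@H](C)C(=O)OCC)[C@](C4OCOO4)(O[Si](CC)(CC)CC)C[C@@H]13 | intermediate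
23 | C12 aldehyde (C11 formyl, 12α-OSiEt3) | CC(C)[C@H]1C2(OCCO2)C[C@]3(C)C[C@H]([C@H](C)C(=O)OCC)[C@](C=O)(O[Si](CC)(CC)CC)C[C@@H]13 | intermediate
24 | cyclopentane-1,3-dione | O=C1CCC(=O)C1 | starting material
25 | 3-bromocyclopent-2-en-1-one | O=C1CCC(Br)=C1 | intermediate
26 | 1-bromo-3-methylenecyclopent-1-ene | C=C1CCC(Br)=C1 | intermediate
27 | (3-methylenecyclopent-1-en-1-yl)lithium | C=C1CCC([Li])=C1 | intermediate
28 | C11 carbinol bearing the 3-methylenecyclopent-1-enyl group (C11 epimers) | CC(C)[C@H]1C2(OCCO2)C[C@]3(C)C[C@H]([C@H](C)C(=O)OCC)[C@](C(O)C4=CC(=C)CC4)(O[Si](CC)(CC)CC)C[C@@H]13 | intermediate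
29 | C11 dienone (C11 ketone between C12 and the cyclopentenyl C10) | CC(C)[C@H]1C2(OCCO2)C[C@]3(C)C[C@H]([C@H](C)C(=O)OCC)[C@](C(=O)C4=CC(=C)CC4)(O[Si](CC)(CC)CC)C[C@@H]13 | intermediate
30 | C11 tertiary alkoxide (drawn as lithium salt) | CC(C)[C@H]1C2(OCCO2)C[C@]3(C)C[C@H]([C@H](C)C(=O)OCC)[C@]([C@](C)([O-])C4=CC(=C)CC4)(O[Si](CC)(CC)CC)C[C@@H]13.[Li+] | intermediate
31 | δ-lactone (C4(=O)–O–C11; 3S, 11R; 3α-methyl, 11β-methyl, 11α-cyclopentenyl, 12α-OSiEt3) | CC(C)[C@H]1C2(OCCO2)C[C@]3(C)C[C@@H]4[C@H](C)C(=O)O[C@](C)(C5=CC(=C)CC5)[C@@]4(O[Si](CC)(CC)CC)C[C@@H]13 | intermediate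
32 | 2-methylenepyran (exocyclic enol ether C5=C4–O–C11; stereocentres as in 31) | CC(C)[C@H]1C2(OCCO2)C[C@]3(C)C[C@@H]4[C@H](C)C(=C)O[C@](C)(C5=CC(=C)CC5)[C@@]4(O[Si](CC)(CC)CC)C[C@@H]13 | intermediate
33 | tetracyclic C4 ketone (C10=C11, C7 methylene, 6S, 12α-OSiEt3, C17 dioxolane) | CC(C)[C@H]1C2(OCCO2)C[C@]3(C)C[C@@H]4[C@H](C)C(=O)C[C@H]5C(=C)CC/C5=C(\C)[C@@]4(O[Si](CC)(CC)CC)C[C@@H]13 | intermediate
34 | C7-methyl C4 ketone (7S) | CC(C)[C@H]1C2(OCCO2)C[C@]3(C)C[C@@H]4[C@H](C)C(=O)C[C@H]5[C@@H](C)CC/C5=C(\C)[C@@]4(O[Si](CC)(CC)CC)C[C@@H]13 | intermediate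
35 | C4 alcohol (C4 epimers) | CC(C)[C@H]1C2(OCCO2)C[C@]3(C)C[C@@H]4[C@H](C)C(O)C[C@H]5[C@@H](C)CC/C5=C(\C)[C@@]4(O[Si](CC)(CC)CC)C[C@@H]13 | intermediate
36 | sodium C4 alkoxide | CC(C)[C@H]1C2(OCCO2)C[C@]3(C)C[C@@H]4[C@H](C)C([O-])C[C@H]5[C@@H](C)CC/C5=C(\C)[C@@]4(O[Si](CC)(CC)CC)C[C@@H]13.[Na+] | intermediate
37 | sodium C4 xanthate | CC(C)[C@H]1C2(OCCO2)C[C@]3(C)C[C@@H]4[C@H](C)C(OC(=S)[S-])C[C@H]5[C@@H](C)CC/C5=C(\C)[C@@]4(O[Si](CC)(CC)CC)C[C@@H]13.[Na+] | intermediate
38 | C4 O-alkyl S-methyl xanthate | CC(C)[C@H]1C2(OCCO2)C[C@]3(C)C[C@@H]4[C@H](C)C(OC(=S)SC)C[C@H]5[C@@H](C)CC/C5=C(\C)[C@@]4(O[Si](CC)(CC)CC)C[C@@H]13 | intermediate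
39 | C4-deoxy silyl ether (C17 dioxolane, C10=C11) | CC(C)[C@H]1C2(OCCO2)C[C@]3(C)C[C@@H]4[C@H](C)CC[C@H]5[C@@H](C)CC/C5=C(\C)[C@@]4(O[Si](CC)(CC)CC)C[C@@H]13 | intermediate
40 | C17 ketone silyl ether | CC(C)[C@H]1C(=O)C[C@]2(C)C[C@@H]3[C@H](C)CC[C@H]4[C@@H](C)CC/C4=C(\C)[C@@]3(O[Si](CC)(CC)CC)C[C@@H]12 | intermediate
41 | tertiary allylic alcohol (C12–OH, C10=C11, C17 ketone) | CC(C)[C@H]1C(=O)C[C@]2(C)C[C@@H]3[C@H](C)CC[C@H]4[C@@H](C)CC/C4=C(\C)[C@@]3(O)C[C@@H]12 | intermediate
42 | CNP0332295.1 (2R,3R,6S,7S,10S,11R,12R,14S,15S,18R) | CC(C)[C@H]1C(=O)C[C@]2(C)C[C@@H]3[C@H](C)CC[C@H]4[C@@H](C)CC[C@]45O[C@]5(C)[C@@]3(O)C[C@@H]12 | target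

**Step count and risks**

Total step count: 28. Longest linear sequence: 25 steps (steps 1–10, 12–14 and 17–28, from 3-methylbut-1-yne 1; 23 steps from (S)-carvone 5).

Steps most likely to fail:

Step 21 (ring expansion). The trans-fused pyran may not reach the twist-boat in which the cyclopentenyl group lies over the enol ether, so that nothing happens below the temperature at which the C11–O bond ionises. The exocyclic enol ether may also migrate into the ring under traces of acid and then rearrange to a six-membered ring, and ionisation followed by recombination may erode the transfer of chirality to C6. Fallback: the C5–C6 bond is made ionically on an activated substrate. The fallback sets out from lactone 31. Addition of LiCH2CO2Me (THF, −78 °C) should give the lactol F1, and dehydration (MsCl, Et3N) the alkylidene pyran ester F2. With Pd(PPh3)4 (zerovalent palladium, DMSO, 60 °C) the allylic C11–O bond should ionise to a π-allylpalladium and β-keto ester enolate pair, and the enolate should close on the less hindered terminus C6 to give the eight-membered β-keto ester F3. Oxidative addition and enolate attack both occur with inversion, so C5 arrives on the face from which oxygen left, as in the sigmatropic shift. Demethoxycarbonylation (LiCl, wet DMSO, 130 °C) comes back to the route at ketone 33.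

Step 19 (C11 centre and lactone). The facial selectivity of the methyl addition may be low or reversed if a chelated transition state competes with the Felkin–Anh one. The silyl group may also migrate from O12 to the new C11 alkoxide, followed by γ-lactonisation through O12, or the alkoxide may epimerise C3 of the lactone. Fallback: the two C11 substituents are introduced in the reverse order, which under one and the same facial bias gives the opposite C11 epimer. The fallback sets out from aldehyde 23. MeMgBr (THF, −78 °C) should give the methyl carbinol F4, and Dess–Martin oxidation the methyl ketone F5. Addition of alkenyllithium 27 (CeCl3, THF, −78 → 0 °C) followed by lactonisation comes back to the route at lactone 31.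

Step 12 (enolate alkylation). The enolate may eliminate the secondary triflate (E2) or be consumed by proton transfer and O-alkylation, which would give low conversion. Fallback: the alkylation is run on a metalated hydrazone, which is more nucleophilic and less basic. The fallback sets out from ketone 15. Me2NNH2 (AcOH cat., EtOH, 60 °C) should give the N,N-dimethylhydrazone F6. Deprotonation with LiN(i-Pr)2 and alkylation with triflate 17 (−78 °C) should give the alkylated hydrazone F7 with the same inversion at C3. Hydrolysis (CuCl2, THF/pH 7 buffer), with equilibration of C2 to the equatorial epimer, comes back to the route at keto ester 19.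

Further compounds
F1 | step 21 | lactol from 31 and LiCH2CO2Me (C4 hemiketal bearing CH2CO2Me) | CC(C)[C@H]1C2(OCCO2)C[C@]3(C)C[C@@H]4[C@H](C)C(O)(CC(=O)OC)O[C@](C)(C5=CC(=C)CC5)[C@@]4(O[Si](CC)(CC)CC)C[C@@H]13
F2 | step 21 | alkylidene pyran ester (C4=C5H–CO2Me enol ether) | CC(C)[C@H]1C2(OCCO2)C[C@]3(C)C[C@@H]4[C@H](C)C(=CC(=O)OC)O[C@](C)(C5=CC(=C)CC5)[C@@]4(O[Si](CC)(CC)CC)C[C@@H]13
F3 | step 21 | eight-membered β-keto ester (33 with CO2Me on C5) | CC(C)[C@H]1C2(OCCO2)C[C@]3(C)C[C@@H]4[C@H](C)C(=O)C(C(=O)OC)[C@H]5C(=C)CC/C5=C(\C)[C@@]4(O[Si](CC)(CC)CC)C[C@@H]13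
F4 | step 19 | C11 methyl carbinol (C11 epimers) | CC(C)[C@H]1C2(OCCO2)C[C@]3(C)C[C@H]([C@H](C)C(=O)OCC)[C@](C(C)O)(O[Si](CC)(CC)CC)C[C@@H]13
F5 | step 19 | C11 methyl ketone (12β-acetyl, 12α-OSiEt3) | CC(C)[C@H]1C2(OCCO2)C[C@]3(C)C[C@H]([C@H](C)C(=O)OCC)[C@](C(C)=O)(O[Si](CC)(CC)CC)C[C@@H]13
F6 | step 12 | N,N-dimethylhydrazone of 15 | CC(C)[C@H]1C2(OCCO2)C[C@]3(C)CCC(=NN(C)C)C[C@@H]13
F7 | step 12 | C2-alkylated N,N-dimethylhydrazone | CC(C)[C@H]1C2(OCCO2)C[C@]3(C)C[C@H]([C@H](C)C(=O)OCC)C(=NN(C)C)C[C@@H]13
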